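## Retrosynthetic overview

- **Feature used:** in ring C the aryl ketone bond C4–C4a ties the carbonyl to a ring A carbon lying between the oxygen-bearing C5 and C8a. The O1–C2(Ph)–C3(OH) unit is an anti ether–alcohol pair, which is the same thing as the 2,3-trans ketol.
- **Disconnection 1 (last skeletal bond made):** C4–C4a, by iodine–lithium exchange at C4a and acylation of the aryllithium by a tethered Weinreb amide. Ring C is the only ring formed; rings A and B are bought.
- **Disconnection 2:** O1–C2, by opening methyl (2R,3S)-3-phenylglycidate at its benzylic carbon with the ring A phenol. Inversion gives 2R, and the untouched epoxide carbon becomes 3R.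
- **Ring A:** 3,5-dimethoxyphenol has two equivalent ortho positions. Two successive acetal-directed lithiations therefore place prenyl (C8) and then iodine (C4a) without having to tell two phenols apart.
- **End game:** the C5 methyl ether, the only one peri to the new carbonyl, is cleaved through MgI2 chelation. The C3 silyl ether is then removed with buffered HF.

Key step: step 8

Assumption: flavanone numbering (O1, C2, C3, C4, C4a, C5 to C8, C8a; rings A, B, C) is used for all intermediates, and glycidate 9 is taken as available in enantiopure form.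

## Route

Step 1
Reactants: 1 3,5-dimethoxyphenol
Product: 2 1,3-dimethoxy-5-(methoxymethoxy)benzene
Conditions: MOMCl, i-Pr2NEt, CH2Cl2, 0 °C → rt
Reagents that add atoms: chloromethyl methyl ether (MOMCl), COCCl
Why: Williamson-type O-alkylation of the phenol with the reactive chloromethyl ether installs the acetal that serves as the ortho-directing group for both metalations.

Step 2
Reactants: 2 1,3-dimethoxy-5-(methoxymethoxy)benzene; 3 prenyl bromide (1-bromo-3-methylbut-2-ene)
Product: 5 1,5-dimethoxy-3-(methoxymethoxy)-2-(3-methylbut-2-enyl)benzene, via aryllithium 4 (not isolated)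
Conditions: n-BuLi (1.1 equiv), THF, 0 °C; then 3, −78 °C → rt
Reagents that add atoms: none
Why: Directed ortho-metalation, in which the OMOM group (a stronger director than OMe) cooperates with the neighbouring methoxy group so that lithium enters one of the two equivalent OMOM/OMe-flanked positions rather than the OMe/OMe site, and the aryllithium then displaces the primary allylic bromide by SN2.

Step 3
Reactants: 5 1,5-dimethoxy-3-(methoxymethoxy)-2-(3-methylbut-2-enyl)benzene
Product: 7 2-iodo-1,5-dimethoxy-3-(methoxymethoxy)-4-(3-methylbut-2-enyl)benzene, via aryllithium 6 (not isolated)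
Conditions: n-BuLi (1.2 equiv), THF, −20 → 0 °C; then I2 in THF, −78 °C; aq. Na2S2O3
Reagents that add atoms: iodine, [I][I]
Why: Second directed ortho-metalation, in which only one OMOM/OMe-flanked C–H is left and the prenyl group turns the acetal chain toward it, so coordination-assisted ring lithiation should outrun removal of the benzylic-allylic hydrogens, and the aryllithium takes up iodine at −78 °C faster than iodine can add to the alkene.

Step 4
Reactants: 7 2-iodo-1,5-dimethoxy-3-(methoxymethoxy)-4-(3-methylbut-2-enyl)benzene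
Product: 8 2-iodo-3,5-dimethoxy-6-(3-methylbut-2-enyl)phenol
Conditions: p-TsOH·H2O (0.1 equiv), MeOH, rt → 40 °C
Reagents that add atoms: none
Why: Acid-catalysed transacetalisation to methanol frees the phenol, and a catalytic sulfonic acid without a halide counter-ion is too mild to protonate the trisubstituted alkene (chroman formation) or to bring about protodeiodination.

Step 5
Reactants: 8 2-iodo-3,5-dimethoxy-6-(3-methylbut-2-enyl)phenol; 9 methyl (2R,3S)-3-phenylglycidate
Product: 10 methyl (2R,3R)-2-hydroxy-3-[2-iodo-3,5-dimethoxy-6-(3-methylbut-2-enyl)phenoxy]-3-phenylpropanoate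
Conditions: Cs2CO3 (0.3 equiv), 9 (1.3 equiv), DMF, 60 °C
Reagents that add atoms: none
Why: Base-catalysed SN2 opening of a trans-3-arylglycidate by a phenoxide takes place at the benzylic carbon anti to the epoxide oxygen, so this carbon is inverted (S to R, the future C2) while the α-carbon (R, the future C3) is untouched, and substoichiometric base keeps the product protonated and so holds back β-elimination and epimerisation.

Step 6
Reactants: 10 methyl (2R,3R)-2-hydroxy-3-[2-iodo-3,5-dimethoxy-6-(3-methylbut-2-enyl)phenoxy]-3-phenylpropanoate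
Product: 11 (2R,3R)-2-hydroxy-3-[2-iodo-3,5-dimethoxy-6-(3-methylbut-2-enyl)phenoxy]-N-methoxy-N-methyl-3-phenylpropanamide
Conditions: MeNHOMe·HCl (3 equiv), AlMe3 (3 equiv), CH2Cl2, 0 °C → rt; aq. Rochelle salt
Reagents that add atoms: N,O-dimethylhydroxylamine hydrochloride, CNOC.Cl
Why: Weinreb aminolysis of the ester with the aluminium amide made from AlMe3 and the amine hydrochloride is chosen over a Grignard-derived amide because it leaves the aryl iodide alone, the free hydroxyl only consuming one more equivalent.

Step 7
Reactants: 11 (2R,3R)-2-hydroxy-3-[2-iodo-3,5-dimethoxy-6-(3-methylbut-2-enyl)phenoxy]-N-methoxy-N-methyl-3-phenylpropanamide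
Product: 12 (2R,3R)-2-(tert-butyldimethylsilyloxy)-3-[2-iodo-3,5-dimethoxy-6-(3-methylbut-2-enyl)phenoxy]-N-methoxy-N-methyl-3-phenylpropanamide
Conditions: TBSOTf (1.5 equiv), 2,6-lutidine, CH2Cl2, 0 °C
Reagents that add atoms: tert-butyldimethylsilyl trifluoromethanesulfonate (TBSOTf), CC(C)(C)[Si](C)(C)OS(=O)(=O)C(F)(F)F
Why: Silylation of the hindered secondary alcohol with a silyl triflate and a non-nucleophilic base removes the acidic O–H before the organolithium step and touches neither stereocenter.

Step 8
Reactants: 12 (2R,3R)-2-(tert-butyldimethylsilyloxy)-3-[2-iodo-3,5-dimethoxy-6-(3-methylbut-2-enyl)phenoxy]-N-methoxy-N-methyl-3-phenylpropanamide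
Product: 15 (2R,3R)-3-(tert-butyldimethylsilyloxy)-5,7-dimethoxy-8-(3-methylbut-2-enyl)-2-phenylchroman-4-one, via aryllithium 13 (not isolated), via lithium hemiaminal alkoxide 14 (not isolated)
Conditions: n-BuLi (1.1 equiv), THF, −95 → −78 °C; AcOH in THF at −78 °C, then pH 7 buffer
Reagents that add atoms: none
Why: n-BuLi attacks the iodine of 12 through an ate complex to give aryllithium 13, which is held by the flanking C5 methoxy and O1 oxygens, is pushed toward the side chain by the C8 prenyl group, and adds to the tethered N-methoxy-N-methylamide carbonyl to form C4–C4a. This is a Parham cyclization (halogen–lithium exchange followed by intramolecular acylation) with a Weinreb amide as internal electrophile, a known way to chroman-4-ones and related benzo-fused ketones. Ring C closes in the 6-exo-trig mode, the carbonyl oxygen staying outside the new six-membered ring. No lasting stereocenter is created, since C4 of the lithium-chelated hemiaminal 14 is transient and becomes the sp2 carbonyl on quench, while C2 and C3 are carried over unchanged from 12. The step needs chemoselectivity (exchange before addition of n-BuLi to the amide or deprotonation at C3–H and the benzylic positions, and no second addition) and site selectivity; the first is secured by the very fast exchange of an aryl iodide at −95 °C and by the persistence of chelate 14, the second by iodine being present only at C4a. The acidic quench at −78 °C neutralises the released lithium amide before the base-sensitive α-silyloxy ketone appears, so C3 and the O1–C2 bond are not put at risk.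

Step 9
Reactants: 15 (2R,3R)-3-(tert-butyldimethylsilyloxy)-5,7-dimethoxy-8-(3-methylbut-2-enyl)-2-phenylchroman-4-one
Product: 17 (2R,3R)-3-(tert-butyldimethylsilyloxy)-5-hydroxy-7-methoxy-8-(3-methylbut-2-enyl)-2-phenylchroman-4-one, via iodomagnesium phenoxide 16 (not isolated)
Conditions: MgI2·OEt2 (3 equiv), THF, 60 °C; aq. NH4Cl/Na2S2O3
Reagents that add atoms: none
Why: Chelation-controlled aryl methyl ether cleavage, in which MgI2 binds between the C4 carbonyl and the peri C5 methoxy oxygen and iodide removes that methyl group by SN2, is known for 5-methoxy-8-prenylflavanones, and the unchelated C7 methoxy group, the alkene and the silyl ether should stay.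

Step 10
Reactants: 17 (2R,3R)-3-(tert-butyldimethylsilyloxy)-5-hydroxy-7-methoxy-8-(3-methylbut-2-enyl)-2-phenylchroman-4-one
Product: 18 (2R,3R)-3,5-dihydroxy-7-methoxy-8-(3-methylbut-2-enyl)-2-phenylchroman-4-one (target)
Conditions: HF·pyridine, pyridine, THF, 0 °C → rt
Reagents that add atoms: none
Why: Fluoride-driven desilylation in a slightly acidic, buffered medium avoids the base-induced ring opening and C2/C3 epimerisation to which 3-hydroxyflavanones are prone, and the diluted reagent does not add to the prenyl alkene.

## Compound list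

1 | 3,5-dimethoxyphenol | COc1cc(O)cc(OC)c1 | starting material
2 | 1,3-dimethoxy-5-(methoxymethoxy)benzene | COCOc1cc(OC)cc(OC)c1 | intermediate
3 | prenyl bromide (1-bromo-3-methylbut-2-ene) | CC(C)=CCBr | starting material
4 | [2,4-dimethoxy-6-(methoxymethoxy)phenyl]lithium (formed in the flask) | COCOc1cc(OC)cc(OC)c1[Li] | intermediate
5 | 1,5-dimethoxy-3-(methoxymethoxy)-2-(3-methylbut-2-enyl)benzene | COCOc1cc(OC)cc(OC)c1CC=C(C)C | intermediate
6 | [2,4-dimethoxy-6-(methoxymethoxy)-5-(3-methylbut-2-enyl)phenyl]lithium (formed in the flask) | COCOc1c([Li])c(OC)cc(OC)c1CC=C(C)C | intermediate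
7 | 2-iodo-1,5-dimethoxy-3-(methoxymethoxy)-4-(3-methylbut-2-enyl)benzene | COCOc1c(I)c(OC)cc(OC)c1CC=C(C)C | intermediate
8 | 2-iodo-3,5-dimethoxy-6-(3-methylbut-2-enyl)phenol | Oc1c(I)c(OC)cc(OC)c1CC=C(C)C | intermediate
9 | methyl (2R,3S)-3-phenylglycidate | COC(=O)[C@@H]1O[C@H]1c1ccccc1 | starting material
10 | methyl (2R,3R)-2-hydroxy-3-[2-iodo-3,5-dimethoxy-6-(3-methylbut-2-enyl)phenoxy]-3-phenylpropanoate | COc1cc(OC)c(I)c(c1CC=C(C)C)O[C@H](c1ccccc1)[C@@H](O)C(=O)OC | intermediate
11 | (2R,3R)-2-hydroxy-3-[2-iodo-3,5-dimethoxy-6-(3-methylbut-2-enyl)phenoxy]-N-methoxy-N-methyl-3-phenylpropanamide | COc1cc(OC)c(I)c(c1CC=C(C)C)O[C@H](c1ccccc1)[C@@H](O)C(=O)N(C)OC | intermediate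
12 | (2R,3R)-2-(tert-butyldimethylsilyloxy)-3-[2-iodo-3,5-dimethoxy-6-(3-methylbut-2-enyl)phenoxy]-N-methoxy-N-methyl-3-phenylpropanamide (key-step precursor) | COc1cc(OC)c(I)c(c1CC=C(C)C)O[C@H](c1ccccc1)[C@@H](O[Si](C)(C)C(C)(C)C)C(=O)N(C)OC | intermediate
13 | C4a-lithio compound from 12, lithium in place of iodine (formed in the flask) | COc1cc(OC)c([Li])c(c1CC=C(C)C)O[C@H](c1ccccc1)[C@@H](O[Si](C)(C)C(C)(C)C)C(=O)N(C)OC | intermediate
14 | lithium alkoxide of the C4 N-methoxy-N-methyl hemiaminal, chelated tetrahedral adduct, C4 configuration not defined (formed in the flask) | COc1cc(OC)c2c(c1CC=C(C)C)O[C@H](c1ccccc1)[C@@H](O[Si](C)(C)C(C)(C)C)C2(O[Li])N(C)OC | intermediate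
15 | (2R,3R)-3-(tert-butyldimethylsilyloxy)-5,7-dimethoxy-8-(3-methylbut-2-enyl)-2-phenylchroman-4-one (key-step product) | COc1cc(OC)c2c(c1CC=C(C)C)O[C@H](c1ccccc1)[C@@H](O[Si](C)(C)C(C)(C)C)C2=O | intermediate
16 | iodomagnesium C5 phenoxide of 17 (formed in the flask) | COc1cc(O[Mg]I)c2c(c1CC=C(C)C)O[C@H](c1ccccc1)[C@@H](O[Si](C)(C)C(C)(C)C)C2=O | intermediate
17 | (2R,3R)-3-(tert-butyldimethylsilyloxy)-5-hydroxy-7-methoxy-8-(3-methylbut-2-enyl)-2-phenylchroman-4-one | COc1cc(O)c2c(c1CC=C(C)C)O[C@H](c1ccccc1)[C@@H](O[Si](C)(C)C(C)(C)C)C2=O | intermediate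
18 | (2R,3R)-3,5-dihydroxy-7-methoxy-8-(3-methylbut-2-enyl)-2-phenylchroman-4-one | COc1cc(O)c2c(c1CC=C(C)C)O[C@H](c1ccccc1)[C@@H](O)C2=O | target

## Step count and risks

Total step count: 10. Longest linear sequence: 10 steps (1 → 18); 3 and 9 are bought.

**Step 8 (ring closure).**
- What may go wrong: n-BuLi may add to the amide carbonyl in competition with the exchange.
- The aryllithium may also be quenched by proton transfer from C3–H or the benzylic C2–H, followed by β-elimination of the phenoxide.
- Closure may also be slow in the crowded, doubly ortho-substituted ether.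
- Fallback (sets out from 12, returns at 15): the same C4–C4a bond is made under non-basic, chromium-mediated conditions.
- Reduction of 12 with DIBAL-H (toluene, −78 °C) should give (2R,3R)-2-(tert-butyldimethylsilyloxy)-3-[2-iodo-3,5-dimethoxy-6-(3-methylbut-2-enyl)phenoxy]-3-phenylpropanal F1.
- An intramolecular Nozaki–Hiyama–Kishi reaction (CrCl2, catalytic NiCl2, DMF, rt) should then close ring C to (2R,3S)-3-(tert-butyldimethylsilyloxy)-5,7-dimethoxy-8-(3-methylbut-2-enyl)-2-phenylchroman-4-ol F2.
- F2 has C2 and C3 arranged in space as in 15 (the C3 descriptor changes only because the ranking of its neighbours changes). It may be either C4 epimer, because Dess–Martin periodinane (NaHCO3, CH2Cl2) oxidises both to 15.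

**Step 5 (aryl ether formation).**
- What may go wrong: attack of the doubly ortho-substituted phenoxide on the secondary benzylic carbon may be slow. Transesterification, β-elimination of the product or attack at the α-carbon could then take over.
- Fallback (sets out from 8, returns at 12): the O1–C2 bond is made by redox condensation on a benzylic alcohol instead of by epoxide opening.
- Commercial methyl (2R,3S)-2,3-dihydroxy-3-phenylpropanoate F3 is silylated at its more acidic, less hindered α-hydroxyl (TBSCl, imidazole, DMF, 0 °C) to methyl (2R,3S)-2-(tert-butyldimethylsilyloxy)-3-hydroxy-3-phenylpropanoate F4.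
- A Mitsunobu reaction of F4 with 8 (PPh3, DIAD, toluene, high concentration, 0 °C → rt) should invert the benzylic carbon. It gives methyl (2R,3R)-2-(tert-butyldimethylsilyloxy)-3-[2-iodo-3,5-dimethoxy-6-(3-methylbut-2-enyl)phenoxy]-3-phenylpropanoate F5.
- Aminolysis as in step 6 (MeNHOMe·HCl, AlMe3, CH2Cl2) then leads to 12.

**Step 3 (second metalation).**
- What may go wrong: removal of a benzylic-allylic hydrogen of the prenyl group, or lithiation between the two methoxy groups, may compete with the wanted ring metalation. The result would be alkene migration or iodine at the future C6.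
- Fallback (sets out from 2, returns at 8): iodine is put in before any alkene is present, and the side chain then comes in by a sigmatropic route without organolithium reagents.
- Aryllithium 4, made from 2 as in step 2, is quenched with I2 to give 2-iodo-1,5-dimethoxy-3-(methoxymethoxy)benzene F6.
- p-TsOH in MeOH frees 2-iodo-3,5-dimethoxyphenol F7.
- Allyl bromide and K2CO3 in acetone give 2-iodo-1,5-dimethoxy-3-(prop-2-enyloxy)benzene F8.
- Aromatic Claisen rearrangement (N,N-diethylaniline, 180 °C) should end at the one free ortho position and give 2-iodo-3,5-dimethoxy-6-(prop-2-enyl)phenol F9.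
- Cross metathesis with 2-methylbut-2-ene (second-generation Grubbs catalyst, CH2Cl2, 40 °C) turns allyl into prenyl and gives 8.

## Further compounds

F1 | step 8 | (2R,3R)-2-(tert-butyldimethylsilyloxy)-3-[2-iodo-3,5-dimethoxy-6-(3-methylbut-2-enyl)phenoxy]-3-phenylpropanal | COc1cc(OC)c(I)c(c1CC=C(C)C)O[C@H](c1ccccc1)[C@@H](O[Si](C)(C)C(C)(C)C)C=O
F2 | step 8 | (2R,3S)-3-(tert-butyldimethylsilyloxy)-5,7-dimethoxy-8-(3-methylbut-2-enyl)-2-phenylchroman-4-ol (C4 epimers) | COc1cc(OC)c2c(c1CC=C(C)C)O[C@H](c1ccccc1)[C@@H](O[Si](C)(C)C(C)(C)C)C2O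
F3 | step 5 | methyl (2R,3S)-2,3-dihydroxy-3-phenylpropanoate | O[C@@H](c1ccccc1)[C@@H](O)C(=O)OC
F4 | step 5 | methyl (2R,3S)-2-(tert-butyldimethylsilyloxy)-3-hydroxy-3-phenylpropanoate | O[C@@H](c1ccccc1)[C@@H](O[Si](C)(C)C(C)(C)C)C(=O)OC
F5 | step 5 | methyl (2R,3R)-2-(tert-butyldimethylsilyloxy)-3-[2-iodo-3,5-dimethoxy-6-(3-methylbut-2-enyl)phenoxy]-3-phenylpropanoate | COc1cc(OC)c(I)c(c1CC=C(C)C)O[C@H](c1ccccc1)[C@@H](O[Si](C)(C)C(C)(C)C)C(=O)OC
F6 | step 3 | 2-iodo-1,5-dimethoxy-3-(methoxymethoxy)benzene | COCOc1cc(OC)cc(OC)c1I
F7 | step 3 | 2-iodo-3,5-dimethoxyphenol | Oc1cc(OC)cc(OC)c1I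
F8 | step 3 | 2-iodo-1,5-dimethoxy-3-(prop-2-enyloxy)benzene | C=CCOc1cc(OC)cc(OC)c1I
F9 | step 3 | 2-iodo-3,5-dimethoxy-6-(prop-2-enyl)phenol | Oc1c(I)c(OC)cc(OC)c1CC=C
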